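**Retrosynthetic overview**

1. Last step: reagent-controlled Shi epoxidation of the E-trisubstituted olefin sets both oxirane centres.
2. Key step: the α-methylene-γ-butyrolactone comes from a two-atom ring expansion of a terminal (R)-oxirane (formal insertion of the C=C=O unit of Ph3P=C=C=O into the CH2–O bond, then Wittig methylenation). The lactone centre is carried over from the oxirane.
3. The aryl allyl ether comes from Mitsunobu coupling of 7-hydroxy-8-methoxycoumarin with an epoxy allylic alcohol.
4. The epoxy allylic alcohol comes from (R)-epichlorohydrin and acetylene (BF3 alkynylation), then Zr-catalysed carboalumination/hydroxymethylation (E-olefin) and oxirane closure.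
5. Ring order: coumarin pyranone (resorcinol → 2-iodo → 2-methoxy → Pechmann with ethyl propiolate), terminal oxirane, lactone (ring expansion), trisubstituted oxirane.

Assumption: NaOMe, Me3Al, formaldehyde, Ph3P=C=C=O and Oxone are treated as reagents that add atoms; the numbered starting materials are 1, 4, 6 and 7.

**Route**

Step 1
Reactants: 1 resorcinol
Product: 2 2-iodobenzene-1,3-diol
Conditions: I2, NaHCO3, H2O, 0 °C → rt
Reagents that add atoms: iodine II
Why: Electrophilic aromatic iodination of the resorcinolate in mildly basic water goes to C2, the position flanked by both hydroxyls, and the 2-iodo compound crystallises.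

Step 2
Reactants: 2 2-iodobenzene-1,3-diol
Product: 3 2-methoxybenzene-1,3-diol
Conditions: NaOMe (5 equiv), CuCl (0.2 equiv), MeOH–DMF, 110 °C; aq HCl work-up
Reagents that add atoms: sodium methoxide [Na+].[O-]C
Why: Copper-catalysed Ullmann-type methoxylation of an ortho-hydroxy aryl iodide (the iodovanillin-to-syringaldehyde type) replaces iodine by OMe and leaves the phenols free.

Step 3
Reactants: 3 2-methoxybenzene-1,3-diol; 4 ethyl propiolate
Product: 5 7-hydroxy-8-methoxy-2H-chromen-2-one
Conditions: ZnCl2 (1 equiv), dioxane, 100 °C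
Reagents that add atoms: none
Why: Pechmann-type hydroarylation/lactonisation, in which the only activated ring position (ortho to one OH, para to the other) adds to the propiolate and the neighbouring OH closes the pyranone, which fixes the 7-OH/8-OMe pattern.

Step 4
Reactants: 6 (R)-epichlorohydrin; 7 acetylene
Product: 9 (2R)-1-chloropent-4-yn-2-ol, via lithium acetylide 8 (not isolated)
Conditions: 7, n-BuLi, THF, −78 °C; BF3·OEt2, then 6, −78 °C; H2O quench
Reagents that add atoms: none
Why: Yamaguchi–Hirao BF3-promoted alkynylation opens the oxirane only at its CH2 terminus, so the stereocentre is untouched and the chlorohydrin is kept without re-closure or scrambling.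

Step 5
Reactants: 9 (2R)-1-chloropent-4-yn-2-ol
Product: 12 (2E)-3-methyl-4-[(2R)-oxiran-2-yl]but-2-en-1-ol, via alkenylalane 10 (not isolated), via chlorohydrin diol 11 (not isolated)
Conditions: Me3Al (3 equiv), Cp2ZrCl2 (0.25 equiv), CH2Cl2, 0 → 23 °C; evaporate; n-BuLi, THF, −78 °C, then (CH2O)n, → 23 °C; 2 M aq NaOH, 23 °C
Reagents that add atoms: trimethylaluminium C[Al](C)C; formaldehyde (from paraformaldehyde) C=O
Why: Negishi Zr-catalysed syn-carboalumination of the terminal alkyne (OH masked in the flask as O–AlMe2) puts Me on the internal carbon cis to Al, the alanate is hydroxymethylated with retention to give the E-allylic alcohol, and the basic work-up closes the chlorohydrin to the (R)-oxirane by intramolecular Williamson reaction without touching the stereocentre.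

Step 6
Reactants: 12 (2E)-3-methyl-4-[(2R)-oxiran-2-yl]but-2-en-1-ol; 5 7-hydroxy-8-methoxy-2H-chromen-2-one
Product: 13 8-methoxy-7-{[(2E)-3-methyl-4-[(2R)-oxiran-2-yl]but-2-en-1-yl]oxy}-2H-chromen-2-one
Conditions: PPh3, DIAD, THF, 0 → 23 °C
Reagents that add atoms: none
Why: Mitsunobu etherification of the primary allylic alcohol with the acidic coumarin phenol is an SN2 reaction at CH2 under neutral conditions that leave the oxirane and the olefin geometry intact.

Step 7
Reactants: 13 8-methoxy-7-{[(2E)-3-methyl-4-[(2R)-oxiran-2-yl]but-2-en-1-yl]oxy}-2H-chromen-2-one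
Product: 15 8-methoxy-7-{[(2E)-3-methyl-4-[(2R)-4-methylidene-5-oxooxolan-2-yl]but-2-en-1-yl]oxy}-2H-chromen-2-one, via lactone ylide 14 (not isolated)
Conditions: Ph3P=C=C=O (1.3 equiv), LiI (20 mol %), THF, 65 °C; then (CH2O)n (5 equiv), 65 °C
Reagents that add atoms: ketenylidenetriphenylphosphorane O=C=C=P(c1ccccc1)(c1ccccc1)c1ccccc1; formaldehyde (from paraformaldehyde) C=O
Why: Proposed new method: a two-atom ring expansion of the oxirane (3 → 5) in which iodide opens the terminal CH2–O bond, the alkoxide adds to the C=O carbon of the cumulated ylide and the resulting ylide carbanion displaces iodide (5-exo-tet, C-alkylation favoured by the soft leaving group), which regenerates LiI and gives the α-phosphoranylidene lactone with retention at the carbinol carbon because its C–O bond is never broken, and this ylide is then methylenated by Wittig reaction with formaldehyde; the closest known reactions are the halide-catalysed insertion of heterocumulenes (CO2, isocyanates) into epoxides, the addition of alcohols to Ph3P=C=C=O and the Wittig olefination of α-phosphoranylidene-γ-butyrolactones.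

Step 8
Reactants: 15 8-methoxy-7-{[(2E)-3-methyl-4-[(2R)-4-methylidene-5-oxooxolan-2-yl]but-2-en-1-yl]oxy}-2H-chromen-2-one
Product: 16 (5S)-5-{[(2R,3R)-3-{[(8-methoxy-2-oxo-2H-chromen-7-yl)oxy]methyl}-2-methyloxiran-2-yl]methyl}-3-methylideneoxolan-2-one
Conditions: D-fructose-derived Shi ketone (1–3 equiv), Oxone, NaHCO3, MeCN–aq Na2EDTA (pH ≈ 8), 0 °C
Reagents that add atoms: potassium peroxymonosulfate (Oxone) [K+].[O-]S(=O)(=O)OO
Why: Shi asymmetric epoxidation, in which the chiral dioxirane attacks only the electron-rich E-trisubstituted olefin (the acrylate and coumarin C=C are electron-poor) through the spiro transition state from the face that gives the (2R,3R)-oxirane (the same sense as (R,R)-trans-β-methylstyrene oxide), under reagent control that does not depend on the remote lactone centre.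

**Compound list**

1 | resorcinol (benzene-1,3-diol) | Oc1cccc(O)c1 | starting material
2 | 2-iodobenzene-1,3-diol | Oc1cccc(O)c1I | intermediate
3 | 2-methoxybenzene-1,3-diol | COc1c(O)cccc1O | intermediate
4 | ethyl propiolate | C#CC(=O)OCC | starting material
5 | 7-hydroxy-8-methoxy-2H-chromen-2-one | COc1c(O)ccc2ccc(=O)oc12 | intermediate
6 | (R)-epichlorohydrin, (2R)-2-(chloromethyl)oxirane | ClC[C@H]1CO1 | starting material
7 | acetylene | C#C | starting material
8 | lithium acetylide | [Li]C#C | intermediate
9 | (2R)-1-chloropent-4-yn-2-ol | C#CC[C@@H](O)CCl | intermediate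
10 | alkenylalane, [(1E,4R)-5-chloro-4-(dimethylalumanyloxy)-2-methylpent-1-en-1-yl]dimethylalumane | C[Al](C)/C=C(C)/C[C@@H](O[Al](C)C)CCl | intermediate
11 | chlorohydrin diol, (2E,5R)-6-chloro-3-methylhex-2-ene-1,5-diol | OC/C=C(C)/C[C@@H](O)CCl | intermediate
12 | (2E)-3-methyl-4-[(2R)-oxiran-2-yl]but-2-en-1-ol | OC/C=C(C)/C[C@@H]1CO1 | intermediate
13 | 8-methoxy-7-{[(2E)-3-methyl-4-[(2R)-oxiran-2-yl]but-2-en-1-yl]oxy}-2H-chromen-2-one | COc1c(OC/C=C(C)/C[C@@H]3CO3)ccc2ccc(=O)oc12 | intermediate
14 | lactone ylide, 8-methoxy-7-{[(2E)-3-methyl-4-[(2R)-5-oxo-4-(triphenyl-λ5-phosphanylidene)oxolan-2-yl]but-2-en-1-yl]oxy}-2H-chromen-2-one | COc1c(OC/C=C(C)/C[C@@H]3CC(=P(c4ccccc4)(c4ccccc4)c4ccccc4)C(=O)O3)ccc2ccc(=O)oc12 | intermediate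
15 | 8-methoxy-7-{[(2E)-3-methyl-4-[(2R)-4-methylidene-5-oxooxolan-2-yl]but-2-en-1-yl]oxy}-2H-chromen-2-one (lactone carbon is R by CIP here; same spatial arrangement as S in 16) | COc1c(OC/C=C(C)/C[C@@H]3CC(=C)C(=O)O3)ccc2ccc(=O)oc12 | intermediate
16 | (5S)-5-{[(2R,3R)-3-{[(8-methoxy-2-oxo-2H-chromen-7-yl)oxy]methyl}-2-methyloxiran-2-yl]methyl}-3-methylideneoxolan-2-one | C=C1C[C@@H](C[C@@]2(C)O[C@@H]2COc2ccc3ccc(=O)oc3c2OC)OC1=O | target

**Totals and risks**

Total step count: 8.
Longest linear sequence: 6 steps (1 → 2 → 3 → 5, then steps 6, 7 and 8; the branch of steps 4 and 5 joins at step 6).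

The three steps most likely to fail:

First, step 7, the proposed ring expansion. The cumulated ylide may O-alkylate instead of C-alkylate, or LiI may not turn over. The fallback uses known chemistry, sets out from 13 and comes back at 15. LiI/AcOH in THF opens the oxirane to the iodohydrin 7-{[(2E,5R)-5-hydroxy-6-iodo-3-methylhex-2-en-1-yl]oxy}-8-methoxy-2H-chromen-2-one F2. DCC/DMAP esterification with diethylphosphonoacetic acid gives (2R,4E)-1-iodo-6-[(8-methoxy-2-oxo-2H-chromen-7-yl)oxy]-4-methylhex-4-en-2-yl (diethoxyphosphoryl)acetate F3. Cs2CO3 in MeCN closes the ring by intramolecular C-alkylation to diethyl [(5R)-5-{(2E)-4-[(8-methoxy-2-oxo-2H-chromen-7-yl)oxy]-2-methylbut-2-en-1-yl}-2-oxooxolan-3-yl]phosphonate F4. Horner–Wadsworth–Emmons reaction with aqueous formaldehyde and K2CO3 then gives 15.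

Second, step 5, where three organometallic operations and the oxirane closure run in one flask. The aluminate/formaldehyde trapping and the in-flask closure are the weak points. The fallback sets out from 9 and comes back at 12. The same carboalumination (alkenylalane 10) is quenched with iodine to isolate (2R,4E)-1-chloro-5-iodo-4-methylpent-4-en-2-ol F1. C1 is then attached by Stille coupling with (tributylstannyl)methanol (Pd(PPh3)4, dioxane, 80 °C) to give diol 11, now isolated. K2CO3 in MeOH closes the oxirane to 12.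

Third, step 8, the late Shi epoxidation. The allylic aryl ether is a deactivated olefin, the lactone is base-sensitive, and the diastereomer ratio rests on reagent control alone. The fallback sets out from 12 and comes back at 16, with the oxirane set earlier under hydroxyl direction. Sharpless asymmetric epoxidation (Ti(OiPr)4, D-(−)-diethyl tartrate, t-BuOOH, 4 Å MS, CH2Cl2, −20 °C) gives [(2R,3R)-3-methyl-3-{[(2R)-oxiran-2-yl]methyl}oxiran-2-yl]methanol F5. Mitsunobu coupling with 5 gives 8-methoxy-7-{[(2R,3R)-3-methyl-3-{[(2R)-oxiran-2-yl]methyl}oxiran-2-yl]methoxy}-2H-chromen-2-one F6. The less hindered terminal oxirane is then ring-expanded as in step 7, through the ylide 8-methoxy-7-{[(2R,3R)-3-methyl-3-{[(2R)-5-oxo-4-(triphenyl-λ5-phosphanylidene)oxolan-2-yl]methyl}oxiran-2-yl]methoxy}-2H-chromen-2-one F7 and formaldehyde, which gives 16 directly. This fallback still depends on the step-7 chemistry tolerating the second oxirane.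

**Further compounds**

F1 | step 5 | (2R,4E)-1-chloro-5-iodo-4-methylpent-4-en-2-ol | I/C=C(C)/C[C@@H](O)CCl
F2 | step 7 | 7-{[(2E,5R)-5-hydroxy-6-iodo-3-methylhex-2-en-1-yl]oxy}-8-methoxy-2H-chromen-2-one | COc1c(OC/C=C(C)/C[C@@H](O)CI)ccc2ccc(=O)oc12
F3 | step 7 | (2R,4E)-1-iodo-6-[(8-methoxy-2-oxo-2H-chromen-7-yl)oxy]-4-methylhex-4-en-2-yl (diethoxyphosphoryl)acetate | COc1c(OC/C=C(C)/C[C@@H](OC(=O)CP(=O)(OCC)OCC)CI)ccc2ccc(=O)oc12
F4 | step 7 | diethyl [(5R)-5-{(2E)-4-[(8-methoxy-2-oxo-2H-chromen-7-yl)oxy]-2-methylbut-2-en-1-yl}-2-oxooxolan-3-yl]phosphonate (mixture at C3) | COc1c(OC/C=C(C)/C[C@@H]3CC(P(=O)(OCC)OCC)C(=O)O3)ccc2ccc(=O)oc12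
F5 | step 8 | [(2R,3R)-3-methyl-3-{[(2R)-oxiran-2-yl]methyl}oxiran-2-yl]methanol | OC[C@H]1O[C@]1(C)C[C@@H]1CO1
F6 | step 8 | 8-methoxy-7-{[(2R,3R)-3-methyl-3-{[(2R)-oxiran-2-yl]methyl}oxiran-2-yl]methoxy}-2H-chromen-2-one | COc1c(OC[C@H]3O[C@]3(C)C[C@@H]4CO4)ccc2ccc(=O)oc12
F7 | step 8 | 8-methoxy-7-{[(2R,3R)-3-methyl-3-{[(2R)-5-oxo-4-(triphenyl-λ5-phosphanylidene)oxolan-2-yl]methyl}oxiran-2-yl]methoxy}-2H-chromen-2-one | COc1c(OC[C@H]3O[C@]3(C)C[C@@H]4CC(=P(c5ccccc5)(c5ccccc5)c5ccccc5)C(=O)O4)ccc2ccc(=O)oc12
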